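**Plan**
1. Enabling feature: in ring A the quaternary C4 carries C19 at the carboxyl level and is bonded to C5, whose C5–C6 bond can be a vinyl group. C19(=O)–C4–C5–C6=C7 is therefore the γ,δ-unsaturated acid of an ester-enolate Claisen rearrangement whose allylic ester is a ten-membered lactone (C19–O–C7).
2. Retrosynthetic cuts, in order: C12–C13 (alkylborane + bromobutenolide); C8–C9, C8–C17 and C7–C8 of ring B (nitro-Michael closure, nitromethane, CO); C4–C5 of ring A (ring contraction, which restores O–C7 as the lactone bond); C19–O (lactonisation); C9–C10 (Claisen); C1–C2 (dianion alkylation); C5=C10 (Wittig).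
3. Forward: the chain C7→C19 is built linearly from (S)-glyceraldehyde acetonide, closed to the ten-membered lactone and contracted to ring A. Ring B is then closed between the vinyl-derived arm and the C9 arm, and the butenolide is attached last.
4. Stereochemistry: C6 of the glyceraldehyde unit is relayed to quaternary C10 by a Claisen rearrangement. C3 comes from a BINAP–ruthenium hydrogenation and is made on purpose with the configuration opposite to the target (3-epi) so that it steers C4/C5 in the ring contraction; it is corrected later by oxidation and axial hydride delivery on the trans-decalin. C8 and C9 follow from chair closure and equilibration.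

Key step: step 13

Remarks: labdane numbering (C1–C20) is used as locants for all intermediates. C4 is an inconsequential mixture of epimers from 8 to 18 (left undefined in those SMILES) because step 13 planarises it. (S)-Glyceraldehyde acetonide and 3-bromofuran-2(5H)-one are taken as purchasable.

Step 1
Reactants: 1 (S)-2,2-dimethyl-1,3-dioxolane-4-carbaldehyde; 2 ethyl 2-(triphenylphosphoranylidene)propanoate
Product: 3 ethyl (2E)-3-[(4R)-2,2-dimethyl-1,3-dioxolan-4-yl]-2-methylprop-2-enoate
Conditions: CH2Cl2, 0 °C → rt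
Reagents that add atoms: none
Why: Wittig olefination with a stabilised α-methyl ylide should give the (E)-trisubstituted enoate (C20 cis to C6) under neutral conditions that do not epimerise the α-alkoxy centre C6, which comes unchanged from 1.

Step 2
Reactants: 3 ethyl (2E)-3-[(4R)-2,2-dimethyl-1,3-dioxolan-4-yl]-2-methylprop-2-enoate
Product: 4 (2E)-3-[(4R)-2,2-dimethyl-1,3-dioxolan-4-yl]-2-methylprop-2-en-1-ol
Conditions: i-Bu2AlH (2.2 equiv), CH2Cl2, −78 °C
Reagents that add atoms: none
Why: Reduction of an α,β-unsaturated ester to the allylic alcohol with i-Bu2AlH at low temperature is a standard 1,2-reduction that leaves the acetonide and the alkene geometry untouched.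

Step 3
Reactants: 4 (2E)-3-[(4R)-2,2-dimethyl-1,3-dioxolan-4-yl]-2-methylprop-2-en-1-ol
Product: 5 (4R)-4-[(1E)-3-bromo-2-methylprop-1-en-1-yl]-2,2-dimethyl-1,3-dioxolane
Conditions: CBr4, PPh3, 2,6-lutidine, CH2Cl2, 0 °C
Reagents that add atoms: carbon tetrabromide, BrC(Br)(Br)Br
Why: Appel bromination converts the primary allylic alcohol to the bromide by SN2 displacement of an alkoxyphosphonium ion, without allylic transposition, and the lutidine buffer protects the acetonide.

Step 4
Reactants: 6 methyl 2-methyl-3-oxobutanoate; 5 (4R)-4-[(1E)-3-bromo-2-methylprop-1-en-1-yl]-2,2-dimethyl-1,3-dioxolane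
Product: 8 methyl (6E)-7-[(4R)-2,2-dimethyl-1,3-dioxolan-4-yl]-2,6-dimethyl-3-oxohept-6-enoate, via dianion 7 (not isolated)
Conditions: NaH, THF, 0 °C; n-BuLi, 0 °C; then 5, 0 °C → rt
Reagents that add atoms: none
Why: γ-Alkylation of a β-keto ester dianion: the more basic terminal carbanion of 7 displaces the primary allylic bromide (SN2) to join C2 to C1, and C4 arises as an epimer mixture that is of no consequence.

Step 5
Reactants: 8 methyl (6E)-7-[(4R)-2,2-dimethyl-1,3-dioxolan-4-yl]-2,6-dimethyl-3-oxohept-6-enoate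
Product: 9 methyl (3S,6E)-7-[(4R)-2,2-dimethyl-1,3-dioxolan-4-yl]-3-hydroxy-2,6-dimethylhept-6-enoate
Conditions: RuCl2[(S)-BINAP](dmf)n (1 mol %), H2 (50 atm), CH2Cl2/MeOH 9:1, 50 °C
Reagents that add atoms: none
Why: Noyori asymmetric hydrogenation of a β-keto ester with the (S)-BINAP complex of divalent ruthenium should set C3 as (S) by catalyst control whatever the configuration at C4, the isolated trisubstituted alkene and (in the largely aprotic medium) the acetonide being expected to survive.

Step 6
Reactants: 9 methyl (3S,6E)-7-[(4R)-2,2-dimethyl-1,3-dioxolan-4-yl]-3-hydroxy-2,6-dimethylhept-6-enoate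
Product: 10 methyl (3S,6E)-3-[(tert-butyldimethylsilyl)oxy]-7-[(4R)-2,2-dimethyl-1,3-dioxolan-4-yl]-2,6-dimethylhept-6-enoate
Conditions: TBSCl, imidazole, DMF, 35 °C
Reagents that add atoms: tert-butyldimethylsilyl chloride, C[Si](C)(Cl)C(C)(C)C
Why: Silylation of a secondary alcohol with TBSCl/imidazole is routine and blocks C3–OH as the bulky group that later directs the ring contraction.

Step 7
Reactants: 10 methyl (3S,6E)-3-[(tert-butyldimethylsilyl)oxy]-7-[(4R)-2,2-dimethyl-1,3-dioxolan-4-yl]-2,6-dimethylhept-6-enoate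
Product: 11 methyl (3S,6E,8R)-3-[(tert-butyldimethylsilyl)oxy]-8,9-dihydroxy-2,6-dimethylnon-6-enoate
Conditions: AcOH/H2O/THF 3:1:1, 40 °C
Reagents that add atoms: none
Why: Acid hydrolysis of a terminal isopropylidene acetal is much faster than cleavage of a hindered secondary silyl ether, so the 6,7-diol is released selectively.

Step 8
Reactants: 11 methyl (3S,6E,8R)-3-[(tert-butyldimethylsilyl)oxy]-8,9-dihydroxy-2,6-dimethylnon-6-enoate
Product: 12 methyl (3S,6E,8R)-3,9-bis[(tert-butyldimethylsilyl)oxy]-8-hydroxy-2,6-dimethylnon-6-enoate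
Conditions: TBSCl (1.05 equiv), imidazole, CH2Cl2, −20 °C
Reagents that add atoms: tert-butyldimethylsilyl chloride, C[Si](C)(Cl)C(C)(C)C
Why: Primary-selective silylation with one equivalent of TBSCl at low temperature differentiates C7–OH from the secondary allylic C6–OH needed for the Claisen step.

Step 9
Reactants: 12 methyl (3S,6E,8R)-3,9-bis[(tert-butyldimethylsilyl)oxy]-8-hydroxy-2,6-dimethylnon-6-enoate
Product: 14 methyl (3S,6S,7E)-3,9-bis[(tert-butyldimethylsilyl)oxy]-2,6-dimethyl-6-(2-oxoethyl)non-7-enoate, via allyl vinyl ether 13 (not isolated)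
Conditions: n-butyl vinyl ether, Pd(OCOCF3)2 (5 mol %), 4,7-diphenyl-1,10-phenanthroline (5 mol %), Et3N, 75 °C; then toluene, 130 °C (sealed tube)
Reagents that add atoms: butyl vinyl ether, C=COCCCC
Why: Transfer vinylation followed by thermal Claisen rearrangement: in the chair transition state the CH2OSi group is equatorial (the axial alternative suffers A(1,3) strain with the cis methyl C20), so C9 is delivered to C10 on the face from which the C6–O bond leaves, which relays the C6 configuration to quaternary C10 and gives the (E)-C5=C6 alkene.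

Step 10
Reactants: 14 methyl (3S,6S,7E)-3,9-bis[(tert-butyldimethylsilyl)oxy]-2,6-dimethyl-6-(2-oxoethyl)non-7-enoate
Product: 15 methyl (3S,6S,7E)-3-[(tert-butyldimethylsilyl)oxy]-6-(2,2-dimethoxyethyl)-9-hydroxy-2,6-dimethylnon-7-enoate
Conditions: HC(OMe)3, MeOH, camphorsulfonic acid (10 mol %), 0 °C → rt
Reagents that add atoms: trimethyl orthoformate, COC(OC)OC; methanol, CO
Why: Acid-catalysed acetalisation masks the C11 aldehyde as a base-stable dimethyl acetal while the same medium methanolyses the primary allylic silyl ether, the hindered secondary C3 silyl ether being cleaved far more slowly.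

Step 11
Reactants: 15 methyl (3S,6S,7E)-3-[(tert-butyldimethylsilyl)oxy]-6-(2,2-dimethoxyethyl)-9-hydroxy-2,6-dimethylnon-7-enoate
Product: 16 (3S,6S,7E)-3-[(tert-butyldimethylsilyl)oxy]-6-(2,2-dimethoxyethyl)-9-hydroxy-2,6-dimethylnon-7-enoic acid
Conditions: LiOH, THF/MeOH/H2O, 40 °C; then dilute HCl to pH 4, 0 °C
Reagents that add atoms: lithium hydroxide, [Li+].[OH-]
Why: Saponification of the methyl ester with LiOH gives the seco acid; the acetal and silyl ether are stable to base and epimerisation at C4 does not matter.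

Step 12
Reactants: 16 (3S,6S,7E)-3-[(tert-butyldimethylsilyl)oxy]-6-(2,2-dimethoxyethyl)-9-hydroxy-2,6-dimethylnon-7-enoic acid
Product: 18 (4S,7S,8E)-4-[(tert-butyldimethylsilyl)oxy]-7-(2,2-dimethoxyethyl)-3,7-dimethyloxacyclodec-8-en-2-one, via mixed anhydride 17 (not isolated)
Conditions: 2-methyl-6-nitrobenzoic anhydride, DMAP, Et3N, toluene (2 mM, slow addition of 16), 40 °C
Reagents that add atoms: none
Why: Shiina macrolactonisation: slow addition keeps the mixed anhydride 17 dilute so that DMAP-mediated acyl transfer to the unhindered allylic C7–OH should outrun oligomerisation, the quaternary C10 and the E-alkene limiting the conformational freedom of the chain; no stereocentre is formed.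

Step 13
Reactants: 18 (4S,7S,8E)-4-[(tert-butyldimethylsilyl)oxy]-7-(2,2-dimethoxyethyl)-3,7-dimethyloxacyclodec-8-en-2-one
Product: 21 (1S,2S,3S,6S)-6-[(tert-butyldimethylsilyl)oxy]-3-(2,2-dimethoxyethyl)-2-ethenyl-1,3-dimethylcyclohexane-1-carboxylic acid, via silyl ketene acetal 19 (not isolated), via trimethylsilyl ester 20 (not isolated)
Conditions: LiN(i-Pr)2 added to 18 and Me3SiCl/Et3N, THF, −78 °C → rt; toluene, 80 °C; then K2CO3 (cat.), MeOH/H2O, rt, pH 5 work-up
Reagents that add atoms: none
Why: Deprotonation at C4 (the only acidic C–H) in the presence of Me3SiCl gives silyl ketene acetal 19, whose ring forces C3 and the ring oxygen cis on C4=C19, and a concerted suprafacial [3,3] shift then bonds C4 to C5 while O–C7 breaks, leaving C19 as a silyl ester and C6=C7 as a vinyl group. The closest known reaction type is the Ireland–Claisen ring contraction of alkenyl macrolactones to cis-2-alkenylcycloalkanecarboxylic acids. Ring A (C4, C3, C2, C1, C10, C5) closes by transannular C–C bonding, a four-atom contraction of the ten-membered ring, through a chair-like six-atom array (the only one that the E-alkene and the ring-cis ketene acetal can reach) fused to a chair-like nascent cyclohexane. C4 and C5 are therefore formed with C19 cis to the vinyl group, and their sense relative to C10 is set by C3: the C3 substituent that ends cis to the vinyl group must lie in the ketene-acetal plane beside the ring oxygen, a site only hydrogen fills without A(1,3) strain, so the (3S)-silyloxy group points outward and equatorial, C20 is equatorial and the C9 arm sits on the face of C18. The step needs this face selectivity and no loss of the β-silyloxy group, which the deliberately chosen 3-epi configuration and the in-situ silylation at −78 °C should secure.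

Step 14
Reactants: 21 (1S,2S,3S,6S)-6-[(tert-butyldimethylsilyl)oxy]-3-(2,2-dimethoxyethyl)-2-ethenyl-1,3-dimethylcyclohexane-1-carboxylic acid
Product: 22 [(1R,2S,3S,6S)-6-[(tert-butyldimethylsilyl)oxy]-3-(2,2-dimethoxyethyl)-2-ethenyl-1,3-dimethylcyclohexyl]methanol
Conditions: LiAlH4, THF, 0 °C → reflux
Reagents that add atoms: none
Why: LiAlH4 reduces the hindered quaternary carboxylic acid to the neopentyl alcohol C19 (hydride reduction), and the acetal, silyl ether and vinyl group are inert to it.

Step 15
Reactants: 22 [(1R,2S,3S,6S)-6-[(tert-butyldimethylsilyl)oxy]-3-(2,2-dimethoxyethyl)-2-ethenyl-1,3-dimethylcyclohexyl]methanol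
Product: 23 4-methoxybenzyl ether of 22 (C19–O–CH2C6H4OMe)
Conditions: NaH, 4-methoxybenzyl chloride, n-Bu4NI (cat.), DMF, 0 °C → rt
Reagents that add atoms: 4-methoxybenzyl chloride, COc1ccc(CCl)cc1
Why: Williamson etherification of the sodium alkoxide with 4-methoxybenzyl chloride (iodide catalysis) protects C19–OH with a group that survives fluoride, hydride, ylide and acid and can be removed oxidatively at the end.

Step 16
Reactants: 23 4-methoxybenzyl ether of 22
Product: 24 ring-A propanal (the C5 vinyl group of 23 converted into C6H2–C7H2–C8HO)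
Conditions: Rh(acac)(CO)2 (1 mol %), Xantphos (2 mol %), CO/H2 1:1 (10 bar), toluene, 80 °C
Reagents that add atoms: carbon monoxide, [C-]#[O+]
Why: Rhodium-catalysed hydroformylation with a wide-bite-angle diphosphine adds the formyl carbon C8 to the terminal carbon C7, the branched position being doubly neopentyl, to give the linear aldehyde.

Step 17
Reactants: 24 ring-A propanal
Product: 27 (E)-nitroalkene (C5 side chain C6H2–C7H2–C8H=C17H–NO2), via nitro alcohol 25 (not isolated), via nitro mesylate 26 (not isolated)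
Conditions: MeNO2, Et3N (cat.), rt; evaporate; MsCl, Et3N, CH2Cl2, 0 °C
Reagents that add atoms: nitromethane, C[N+](=O)[O-]
Why: Henry addition of nitromethane to the aldehyde followed by mesylation and E1cB elimination gives the (E)-nitroalkene, which makes C8 electrophilic and carries C17 as a masked carbonyl carbon.

Step 18
Reactants: 27 (E)-nitroalkene
Product: 28 nitroalkene aldehyde (C10 arm CH2–C11HO)
Conditions: pyridinium p-toluenesulfonate, acetone/H2O 10:1, 50 °C
Reagents that add atoms: water, O
Why: Mild acid hydrolysis of the dimethyl acetal frees the C11 aldehyde; the nitroalkene, the benzyl-type ether and the hindered secondary silyl ether tolerate pyridinium tosylate in wet acetone.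

Step 19
Reactants: 28 nitroalkene aldehyde
Product: 29 trans-decalin nitro aldehyde (C9 formyl and C8 nitromethyl both equatorial; 3-epi silyl ether; 19-O-4-methoxybenzyl)
Conditions: pyrrolidine (20 mol %), AcOH (20 mol %), CHCl3, rt
Reagents that add atoms: none
Why: Enamine-mediated intramolecular Michael addition (6-exo-trig) of the C11 aldehyde to the nitroalkene: only the ring-A chair with both arms equatorial can cyclise, so ring B is trans-fused, the nitrovinyl unit avoids the axial C20 methyl and so places C17 equatorial at C8, and the enolisable C9 formyl group equilibrates to the equatorial position.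

Step 20
Reactants: 29 trans-decalin nitro aldehyde
Product: 30 C9-vinyl nitro decalin (C11=C12)
Conditions: Ph3PCH3Br (3 equiv), KOt-Bu (3 equiv), THF, 0 °C → rt; AcOH quench
Reagents that add atoms: methyltriphenylphosphonium bromide, C[P+](c1ccccc1)(c1ccccc1)c1ccccc1.[Br-]
Why: Wittig methylenation of the aldehyde converts C11 into the vinyl group C11=C12; an excess of ylide is used because one equivalent is consumed by deprotonation of the nitroalkane, and C9, from now on not enolisable, keeps its equatorial configuration.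

Step 21
Reactants: 30 C9-vinyl nitro decalin
Product: 31 3-epi alcohol (axial C3–OH)
Conditions: HF (48 % aq.), MeCN, 40 °C
Reagents that add atoms: none
Why: Fluoride cleaves the Si–O bond of the hindered axial silyl ether (desilylation with aqueous HF), while the 4-methoxybenzyl ether, the nitro group and the alkene are unaffected.

Step 22
Reactants: 31 3-epi alcohol
Product: 32 C3 ketone
Conditions: Dess–Martin periodinane, NaHCO3, CH2Cl2, rt
Reagents that add atoms: none
Why: Dess–Martin oxidation of the axial secondary alcohol gives the C3 ketone under buffered, non-basic conditions that leave the primary nitroalkane and the 4-methoxybenzyl ether intact, which erases the temporary 3-epi centre.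

Step 23
Reactants: 32 C3 ketone
Product: 34 keto aldehyde (C17 formyl at C8), via sodium nitronate 33 (not isolated)
Conditions: NaOMe, MeOH, 0 °C; then TiCl3, NH4OAc, H2O (pH 5–6), 0 °C → rt
Reagents that add atoms: water, O
Why: Reductive Nef reaction: the nitronate 33 is reduced and hydrolysed by buffered aqueous TiCl3 (trivalent titanium) to the C17 aldehyde, conditions under which ketones and isolated alkenes are not reduced.

Step 24
Reactants: 34 keto aldehyde
Product: 35 3,17-diol (19-O-4-methoxybenzyl; C9 vinyl)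
Conditions: K2CO3 (cat.), MeOH, rt; then NaBH4, 0 °C
Reagents that add atoms: none
Why: Base equilibration leaves the C8 formyl group equatorial, and NaBH4 then reduces it and the C3 ketone (carbonyl reduction), hydride reaching C3 along the axial trajectory on the face opposite the axial C19 and C20 groups to give the equatorial 3-alcohol of the target.

Step 25
Reactants: 35 3,17-diol; 36 3-bromofuran-2(5H)-one
Product: 38 19-O-(4-methoxybenzyl)-14-deoxy-17-hydroxyandrographolide, via alkylborane 37 (not isolated)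
Conditions: 9-BBN dimer (excess), THF, rt → 50 °C; then 36, PdCl2(dppf) (10 mol %), Ph3As, Cs2CO3, DMF/H2O, rt
Reagents that add atoms: none
Why: Anti-Markovnikov hydroboration of the only alkene followed by B-alkyl Suzuki–Miyaura coupling with the α-bromobutenolide forms C12–C13 with the ring alkene already in its conjugated position, and no stereocentre is created.

Step 26
Reactants: 38 19-O-(4-methoxybenzyl)-14-deoxy-17-hydroxyandrographolide
Product: 39 14-deoxy-17-hydroxyandrographolide
Conditions: DDQ, CH2Cl2/pH 7 buffer, 0 °C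
Reagents that add atoms: none
Why: Oxidative cleavage of the 4-methoxybenzyl ether with DDQ in wet dichloromethane (oxidation to the oxocarbenium ion and hydrolysis) frees C19–OH without touching the butenolide or the other alcohols.

**Compound list**
1 | (S)-2,2-dimethyl-1,3-dioxolane-4-carbaldehyde | O=C[C@@H]1COC(C)(C)O1 | starting material
2 | ethyl 2-(triphenylphosphoranylidene)propanoate | CCOC(=O)C(C)=P(c1ccccc1)(c1ccccc1)c1ccccc1 | starting material
3 | ethyl (2E)-3-[(4R)-2,2-dimethyl-1,3-dioxolan-4-yl]-2-methylprop-2-enoate | CCOC(=O)/C(C)=C/[C@@H]1COC(C)(C)O1 | intermediate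
4 | (2E)-3-[(4R)-2,2-dimethyl-1,3-dioxolan-4-yl]-2-methylprop-2-en-1-ol | OC/C(C)=C/[C@@H]1COC(C)(C)O1 | intermediate
5 | (4R)-4-[(1E)-3-bromo-2-methylprop-1-en-1-yl]-2,2-dimethyl-1,3-dioxolane | BrC/C(C)=C/[C@@H]1COC(C)(C)O1 | intermediate
6 | methyl 2-methyl-3-oxobutanoate | COC(=O)C(C)C(C)=O | starting material
7 | sodium lithium dianion (bis-enolate) of methyl 2-methyl-3-oxobutanoate | COC([O-])=C(C)C([O-])=C.[Na+].[Li+] | intermediate
8 | methyl (6E)-7-[(4R)-2,2-dimethyl-1,3-dioxolan-4-yl]-2,6-dimethyl-3-oxohept-6-enoate (C2 epimers) | COC(=O)C(C)C(=O)CC/C(C)=C/[C@@H]1COC(C)(C)O1 | intermediate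
9 | methyl (3S,6E)-7-[(4R)-2,2-dimethyl-1,3-dioxolan-4-yl]-3-hydroxy-2,6-dimethylhept-6-enoate | COC(=O)C(C)[C@@H](O)CC/C(C)=C/[C@@H]1COC(C)(C)O1 | intermediate
10 | methyl (3S,6E)-3-[(tert-butyldimethylsilyl)oxy]-7-[(4R)-2,2-dimethyl-1,3-dioxolan-4-yl]-2,6-dimethylhept-6-enoate | COC(=O)C(C)[C@@H](O[Si](C)(C)C(C)(C)C)CC/C(C)=C/[C@@H]1COC(C)(C)O1 | intermediate
11 | methyl (3S,6E,8R)-3-[(tert-butyldimethylsilyl)oxy]-8,9-dihydroxy-2,6-dimethylnon-6-enoate | COC(=O)C(C)[C@@H](O[Si](C)(C)C(C)(C)C)CC/C(C)=C/[C@@H](O)CO | intermediate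
12 | methyl (3S,6E,8R)-3,9-bis[(tert-butyldimethylsilyl)oxy]-8-hydroxy-2,6-dimethylnon-6-enoate | COC(=O)C(C)[C@@H](O[Si](C)(C)C(C)(C)C)CC/C(C)=C/[C@@H](O)CO[Si](C)(C)C(C)(C)C | intermediate
13 | methyl (3S,6E,8R)-3,9-bis[(tert-butyldimethylsilyl)oxy]-8-(ethenyloxy)-2,6-dimethylnon-6-enoate (allyl vinyl ether) | COC(=O)C(C)[C@@H](O[Si](C)(C)C(C)(C)C)CC/C(C)=C/[C@@H](OC=C)CO[Si](C)(C)C(C)(C)C | intermediate
14 | methyl (3S,6S,7E)-3,9-bis[(tert-butyldimethylsilyl)oxy]-2,6-dimethyl-6-(2-oxoethyl)non-7-enoate | COC(=O)C(C)[C@@H](O[Si](C)(C)C(C)(C)C)CC[C@@](C)(CC=O)/C=C/CO[Si](C)(C)C(C)(C)C | intermediate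
15 | methyl (3S,6S,7E)-3-[(tert-butyldimethylsilyl)oxy]-6-(2,2-dimethoxyethyl)-9-hydroxy-2,6-dimethylnon-7-enoate | COC(=O)C(C)[C@@H](O[Si](C)(C)C(C)(C)C)CC[C@@](C)(CC(OC)OC)/C=C/CO | intermediate
16 | (3S,6S,7E)-3-[(tert-butyldimethylsilyl)oxy]-6-(2,2-dimethoxyethyl)-9-hydroxy-2,6-dimethylnon-7-enoic acid | OC(=O)C(C)[C@@H](O[Si](C)(C)C(C)(C)C)CC[C@@](C)(CC(OC)OC)/C=C/CO | intermediate
17 | mixed anhydride of 16 with 2-methyl-6-nitrobenzoic acid | Cc1cccc([N+](=O)[O-])c1C(=O)OC(=O)C(C)[C@@H](O[Si](C)(C)C(C)(C)C)CC[C@@](C)(CC(OC)OC)/C=C/CO | intermediate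
18 | (4S,7S,8E)-4-[(tert-butyldimethylsilyl)oxy]-7-(2,2-dimethoxyethyl)-3,7-dimethyloxacyclodec-8-en-2-one (ten-membered lactone; C19 = ring C2, C7 = ring C10) | O=C1OC/C=C/[C@](C)(CC(OC)OC)CC[C@H](O[Si](C)(C)C(C)(C)C)C1C | intermediate
19 | trimethylsilyl ketene acetal of 18 (C4=C19 with C3 and ring O cis) | C/C1=C(\O[Si](C)(C)C)OC/C=C/[C@](C)(CC(OC)OC)CC[C@@H]1O[Si](C)(C)C(C)(C)C | intermediate
20 | trimethylsilyl ester of 21 | C[C@]1(C(=O)O[Si](C)(C)C)[C@@H](C=C)[C@](C)(CC(OC)OC)CC[C@@H]1O[Si](C)(C)C(C)(C)C | intermediate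
21 | (1S,2S,3S,6S)-6-[(tert-butyldimethylsilyl)oxy]-3-(2,2-dimethoxyethyl)-2-ethenyl-1,3-dimethylcyclohexane-1-carboxylic acid (ring A; carboxyl cis to the vinyl group and to the C10 methyl, trans to the silyloxy group) | C[C@]1(C(=O)O)[C@@H](C=C)[C@](C)(CC(OC)OC)CC[C@@H]1O[Si](C)(C)C(C)(C)C | intermediate
22 | [(1R,2S,3S,6S)-6-[(tert-butyldimethylsilyl)oxy]-3-(2,2-dimethoxyethyl)-2-ethenyl-1,3-dimethylcyclohexyl]methanol | C[C@]1(CO)[C@@H](C=C)[C@](C)(CC(OC)OC)CC[C@@H]1O[Si](C)(C)C(C)(C)C | intermediate
23 | 4-methoxybenzyl ether of 22 | C[C@]1(COCc2ccc(OC)cc2)[C@@H](C=C)[C@](C)(CC(OC)OC)CC[C@@H]1O[Si](C)(C)C(C)(C)C | intermediate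
24 | ring-A propanal (C5 bears CH2CH2CHO; otherwise as 23) | C[C@]1(COCc2ccc(OC)cc2)[C@@H](CCC=O)[C@](C)(CC(OC)OC)CC[C@@H]1O[Si](C)(C)C(C)(C)C | intermediate
25 | nitro alcohol (C5 bears CH2CH2CH(OH)CH2NO2; carbinol epimers) | C[C@]1(COCc2ccc(OC)cc2)[C@@H](CCC(O)C[N+](=O)[O-])[C@](C)(CC(OC)OC)CC[C@@H]1O[Si](C)(C)C(C)(C)C | intermediate
26 | methanesulfonate of 25 | C[C@]1(COCc2ccc(OC)cc2)[C@@H](CCC(OS(C)(=O)=O)C[N+](=O)[O-])[C@](C)(CC(OC)OC)CC[C@@H]1O[Si](C)(C)C(C)(C)C | intermediate
27 | (E)-nitroalkene (C5 bears CH2CH2CH=CHNO2; acetal arm on C10) | C[C@]1(COCc2ccc(OC)cc2)[C@@H](CC/C=C/[N+](=O)[O-])[C@](C)(CC(OC)OC)CC[C@@H]1O[Si](C)(C)C(C)(C)C | intermediate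
28 | nitroalkene aldehyde (C10 bears CH2CHO) | C[C@]1(COCc2ccc(OC)cc2)[C@@H](CC/C=C/[N+](=O)[O-])[C@](C)(CC=O)CC[C@@H]1O[Si](C)(C)C(C)(C)C | intermediate
29 | trans-decalin nitro aldehyde (C9 equatorial CHO, C8 equatorial CH2NO2, 3-epi OTBS axial, 19-O-4-methoxybenzyl; C4, C5, C8, C9, C10 as in the target) | C[C@]1(COCc3ccc(OC)cc3)[C@H]2CC[C@H](C[N+](=O)[O-])[C@@H](C=O)[C@]2(C)CC[C@@H]1O[Si](C)(C)C(C)(C)C | intermediate
30 | C9-vinyl nitro decalin (CHO of 29 replaced by CH=CH2) | C[C@]1(COCc3ccc(OC)cc3)[C@H]2CC[C@H](C[N+](=O)[O-])[C@@H](C=C)[C@]2(C)CC[C@@H]1O[Si](C)(C)C(C)(C)C | intermediate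
31 | 3-epi alcohol (axial C3–OH; otherwise as 30) | C[C@]1(COCc3ccc(OC)cc3)[C@H]2CC[C@H](C[N+](=O)[O-])[C@@H](C=C)[C@]2(C)CC[C@@H]1O | intermediate
32 | C3 ketone (otherwise as 31) | C[C@]1(COCc3ccc(OC)cc3)[C@H]2CC[C@H](C[N+](=O)[O-])[C@@H](C=C)[C@]2(C)CCC1=O | intermediate
33 | sodium nitronate of 32 | C[C@]1(COCc3ccc(OC)cc3)[C@H]2CC[C@H](C=[N+]([O-])[O-])[C@@H](C=C)[C@]2(C)CCC1=O.[Na+] | intermediate
34 | keto aldehyde (C3 ketone, C8 equatorial CHO, C9 vinyl) | C[C@]1(COCc3ccc(OC)cc3)[C@H]2CC[C@H](C=O)[C@@H](C=C)[C@]2(C)CCC1=O | intermediate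
35 | 3,17-diol (equatorial C3–OH, C8 equatorial CH2OH, C9 vinyl, 19-O-4-methoxybenzyl) | C[C@]1(COCc3ccc(OC)cc3)[C@H]2CC[C@H](CO)[C@@H](C=C)[C@]2(C)CC[C@H]1O | intermediate
36 | 3-bromofuran-2(5H)-one | O=C1OCC=C1Br | starting material
37 | C12 9-borabicyclo[3.3.1]nonan-9-yl adduct of 35 (alkylborane) | C[C@]1(COCc3ccc(OC)cc3)[C@H]2CC[C@H](CO)[C@@H](CCB4C5CCCC4CCC5)[C@]2(C)CC[C@H]1O | intermediate
38 | 19-O-(4-methoxybenzyl)-14-deoxy-17-hydroxyandrographolide | C[C@]1(COCc4ccc(OC)cc4)[C@H]2CC[C@H](CO)[C@@H](CCC3=CCOC3=O)[C@]2(C)CC[C@H]1O | intermediate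
39 | 14-deoxy-17-hydroxyandrographolide | C[C@]1(CO)[C@H]2CC[C@H](CO)[C@@H](CCC3=CCOC3=O)[C@]2(C)CC[C@H]1O | target

**Step count and risks**

Total steps: 26. Longest linear sequence: 26 steps (1 → 39).

Steps most likely to fail:

Step 13. Bond formation could occur on the other face of the ketene acetal, so that C4/C5 form with the wrong sense relative to C10, or silanolate could be lost from the lactone enolate before it is silylated.

Step 12. Intermolecular acylation (diolide and oligomer formation) may outrun closure of the strained ten-membered ring. The fallback sets out from seco acid 16 and activates the alcohol instead of the acid: Mitsunobu macrolactonisation (PPh3, diisopropyl azodicarboxylate, toluene, high dilution, 0 °C → rt) turns the primary allylic C7–OH into an alkoxyphosphonium ion that the carboxylate displaces by SN2. No new isolable compound is made, and the route is rejoined at lactone 18.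

Step 25. Transmetalation of the hindered alkylborane may be slow, so that protodeboronation and base-induced ring opening or double-bond migration of the bromobutenolide compete. The fallback sets out from diol 35 and avoids base. Hydroboration with 9-BBN followed by iodination (I2, NaOMe, MeOH) gives the primary iodide F1 (C12–I). A nickel-catalysed reductive cross-electrophile coupling of this alkyl iodide with alkenyl bromide 36 (NiBr2(MeOCH2CH2OMe), 4,4′-di-tert-butyl-2,2′-bipyridine, Zn, N,N-dimethylacetamide, rt), a known coupling class that tolerates free hydroxyl groups, then gives 38, where the route is rejoined.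

**Further compounds**
F0 | step 12 | none | none
F1 | step 25 | C12 iodide derived from 35 (C9 bears CH2CH2I) | C[C@]1(COCc3ccc(OC)cc3)[C@H]2CC[C@H](CO)[C@@H](CCI)[C@]2(C)CC[C@H]1O
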